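I read the gap first.

| setting | south | south-west | flask |
|---|---|---|---|
| L | 0.54 M | 1.2 M | 0.80 M |
| J | 8 mM | 8 mM | 8.00 mM |
| D | 8 mM | 8 mM | 8.0 mM |
| remark | run made earlier | run made earlier |  |
| time |  |  | 6.0 min |

| run | time / min | Q / % | L / % |
|---|---|---|---|
| south | 0.500 | 0.1 | 96.6 |
| south | 0.833 | 1.2 | 94.7 |
| south | 1.33 | 1.8 | 92.8 |
| south | 2.00 | 3.3 | 89.0 |
| south | 4.00 | 6.4 | 77.9 |
| south | 6.00 | 9.4 | 69.3 |
| south-west | 0.417 | 0.6 | 96.5 |
| south-west | 1.33 | 3.1 | 92.1 |
| south-west | 2.00 | 4.9 | 87.2 |
| south-west | 3.00 | 8.0 | 81.0 |
| south-west | 5.00 | 12.3 | 70.9 |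
| south-west | 6.00 | 14.9 | 65.7 |

(readings scatter by 0.5 percentage points)

- the average divides the monomer in chains by the number of chains begun, living and dead together
- the earlier runs do not show the number of chains; that part of a forecast is a guess

- average number of monomer units in a chain (chains begun, living or dead) at 6.0 min
- part of the L that has reacted at 6.0 min

In the south run at 6.00 min, the L lost was more than the Q found, leaving a gap of 21.3% of the charge. The south-west gap was 19.4%, though that charge was about twice the south one. So I divided each gap by the time and by the mean of one and the final L fraction, which gave 0.0419 min⁻¹ and 0.0390 min⁻¹. I carried their mean, 0.0405 min⁻¹, as the leak constant, a first-order constant read from the runs: the fraction of the L present that is lost per minute without appearing as Q.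

But Q rose with the charge, so interpolating on the logarithm of the charge gave the new flask 11.8% as Q. With L held at its full charge, the leak took 24.3%, leaving an L fraction of 63.9%. I put that answer back in and went round once more, so the gap became 19.9% and c became 31.7%. For the chains I guessed that Q alone was in them and that each charged D began one, which gave dp 11.8.

The forecast stood higher than mine on c and on dp, at 32.5% (31% to 34%) and 21 (10 to 36), and it said of the chains, "this part is a guess".

The flask gave c 33.1% and dp 13.5.

    L + D → X + Q (k = 0.520 L mol⁻¹ min⁻¹)
    L + X → Q + X, rate k2*[X]*[L] (k = 9.00 L mol⁻¹ min⁻¹)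
    X + J → Z (k = 54.0 L mol⁻¹ min⁻¹)
    L → G (k = 0.0430 min⁻¹)
    X → E (k = 0.00710 min⁻¹)

In the flask the gap was G. At 6.00 min in the flask, the path from L to G used L at 2.0 times the rate of the path from L to Q, and G stood at 21.3% against 11.8% for Q. The leak constant with the flask's simulated L gave 20.3% for G. In the neighbour flask, the same charge read at 15 min, it gave 42.3%, and G stood at 41.3%.

(All runs are calculated for substances that don't exist, and the scatter is random.)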